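**Structural features**

The target is a pentacyclic prenylated flavonoid whose core is a dibenzo-fused 2,8-dioxabicyclo[3.3.1]nonane. Ring C (O1, C2, C3, C4, C4a, C8a; flavanone numbering) is bridged by a second six-membered ring made of C2, C3, C4, the hemiketal oxygen and the C1'–C6' edge of ring B. Ring A is fully substituted: methoxy at C5, a 2,2-dimethyl-2H-pyran fused across C6–C7 with its oxygen on C7, a prenyl group at C8, and ring C at C4a/C8a. The two stereocentres, C2 (benzylic ether CH) and C4 (hemiketal carbon), are the bridgeheads and stand 1,3 to each other across the C3 methylene. The bridge can span only one face, so C4 follows from C2 and only the R configuration at C2 has to be created. Fragile groups are the hemiketal (ring–chain tautomer of a 2',6'-dihydroxyflavanone), the C2–O1 bond (ionisable in acid, opened to a chalcone by base in the open form), and the prenyl and chromene double bonds, which exclude hydrogenation, strong electrophiles, oxidants and hot acid. The real difficulty is the hexasubstituted ring A with its fixed order of substituents and the absolute configuration at C2, which carries a di-ortho-substituted aryl ring. The key step uses the fact that C4 is one carbon at the carbonyl oxidation level between C4a and C3, and that C2–C3 can be carried as an alkyne: ring C then divides into an aryl iodide (iodine on C4a, oxygen on C8a), carbon monoxide and the ring B arylacetylene.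

**Logic of the disconnections**

22 ⇒ 21 ⇒ 20. The hemiketal C4–O bond is opened (ring–chain tautomerism) and the two ring B phenols are masked as acetals. This removes the bicycle and the C4 stereocentre and leaves one stereocentre in a monocyclic ring C. The forward step must unmask without base (retro-oxa-Michael opening) and with acid mild enough not to ionise C2–O1 or touch the two alkenes.

20 ⇒ 18. The C2–H bond is removed, so the only stereocentre is traced back to the planar C2=C3 bond of 18. The gain is an achiral, conjugated precursor. The demand is hydride delivery to one face of a hindered C2, with no 1,2-reduction at C4 and no reaction at the prenyl and chromene alkenes.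

18 ⇒ 11 + 15 + 14. C4a–C4, C4–C3 and O1–C2 are cut, so ring C falls into an aryl iodide, a one-carbon unit and a terminal alkyne. Ring A then needs only a halogen at its last free position, and ring B arrives intact. The forward step must insert 15 before the alkyne is transferred and must close 6-endo, not 5-exo.

11 ⇒ 10 ⇒ 9. The O-acetyl bond and then the C–I bond are cut. The acetate is a design change relative to the free phenol: it prevents a phenoxide next to the reacting carbon and is lost in the key step itself. The iodination must be faster on the ring than on the prenyl alkene that sits next to the free hydroxyl.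

9 ⇒ 6 + 7. The aryl–vinyl carbon bond and the O–CMe2 bond of the dimethylpyran are cut. Because 6 is symmetric and its position between the hydroxyls is blocked, only one regioisomer can arise. The forward step must stop after one annulation.

6 ⇒ 5 ⇒ 2 + 3 ⇒ 1. The aryl–CH2 bond of the prenyl group is cut at the carbon flanked by two oxygens, the most acidic ring position once both oxygens are acetals. This reduces ring A to a commercial phenol and an allylic bromide. The demands are regioselective metalation, substitution at the primary carbon of 3, and acetal removal without addition of the freed phenols to the prenyl group.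

14 ⇒ 13 ⇒ 12. The terminal alkyne carbon is removed (one-carbon homologation of an aldehyde) and the acetals are taken off. The demand is a homologation that tolerates a hindered, electron-rich, non-enolisable aldehyde.

**Other disconnections considered**

Alternative 1: The cut opens ring A at C4a–C5 and C8–C8a. This gives dienophile A2, a 5-bromo-2,3-dihydro-4H-pyran-4-one that already carries C2 and ring B, and diene A3, a 1,1-dimethoxy-3-silyloxy triene with the prenyl group on its reacting terminus. In the forward step the silyl enol ether terminus of A3 (future C8) bonds to the oxygen-bearing β-carbon of A2 (future C8a) and the ketene acetal carbon (future C5) bonds to the brominated α-carbon (future C4a). Three eliminations (bromide, one methoxy group, the silyl group) then aromatise the ring to A1.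
- In its favour: the polarity of both partners fixes the ring A pattern, and no transition metal or toxic gas is needed.
- Where it is the better: C2 can be set at the start by a catalytic asymmetric hetero-Diels–Alder reaction of 13, a better-precedented way to the stereocentre than hydride delivery to the hindered flavone 18.
- Against it here: A1 stops one ring short. The dimethylpyran must be annulated afterwards with amine and heat on a flavanone that opens to its chalcone under those conditions, so C2 is put at risk late. A2 is a vinylogous ester and a weak dienophile, and A3 is substituted at its reacting terminus and moisture-sensitive.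
- Comparison: on convergence the two plans are equal. On mechanism the chosen plan rests on a catalytic cycle that tolerates the complete ring A, while this one needs a thermal cycloaddition of two deactivated partners. On step count they are about equal once the preparation of A3 and the late pyran annulation are counted.

Alternative 2: The cut takes ring B apart at C1'–C2' and C5'–C6' (cycloaddition and electrocyclisation bonds) and at C3'–C4' (made by the 1,2-shift of the Wolff rearrangement; C2'–C3' is already present in the diazo ketone). The precursors are the siloxyalkyne A5, in which the alkyne stands on C2 of a ketal-protected ring A/C unit, and diazo ketone A6. In the forward step irradiation of A6 gives vinylketene A7. Its carbonyl carbon bonds to the alkyne carbon on C2 in a [2+2] addition, the adduct opens in a four-electron process and recloses in a six-electron process, and tautomerisation gives A4 with hydroxyl and silyloxy groups flanking C1'.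
- In its favour: the conditions are neutral, the placement of both oxygens is regiospecific, and ring B appears with one free phenol.
- Where it is the equal or the better: C2 would be set on a precursor without the di-ortho-substituted aryl group, which is easier than step 10.
- Against it here: ring B is the one part of the target that is commercial with its oxygens in place (12), so building it costs many extra steps (ynol silyl ether, diazo ketone, ketal on and off). The 2H-chromene is photolabile (ring opening to a quinone methide) and, like the prenyl group, can add to A7. The differentiation of the two ring B oxygens is of no use, since both end as equivalent phenols before bridging. Acid is still needed to remove the ketal.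
- Comparison: on structure it answers a problem the target does not pose. On mechanism it is clean but photochemically at odds with ring A. On step count it is clearly longer.

Alternative 3: The cut removes C2–C1' and the hemiketal C4–O bond. It leads to chromone A9, which lacks a 2-substituent, and cyclohexane-1,3-dione A10. In the forward step a silyl triflate converts A9 into the 4-silyloxybenzopyrylium triflate A11. A chiral anion-binding hydrogen-bond donor pairs with the triflate while the enol carbon of A10 adds to C2. After desilylation the enol oxygen closes on C4 to give A8.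
- Where it is the better: on structure. Both stereocentres and the whole bicyclic ketal are made in one operation, and the ring B unit needs no protecting groups and no acid deprotection.
- Against it here: A8 is one dehydrogenation short of the target, and the cyclohexenone must be aromatised. The usual ways (α-halogenation or selenation and elimination, quinone oxidants, divalent palladium with an oxidant) all attack the prenyl and chromene alkenes or the electron-rich ring A. The ion-pair addition is precedented for simpler nucleophiles and chromones than a cyclic 1,3-dione and a chromone with a peri methoxy group. A9 needs an acetyl group on 9 next to a prenyl-flanked phenol.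
- Comparison: step count is equal or slightly shorter on paper. The mechanism is less secured, and the risk is moved to a late oxidation, where the chosen plan has only a deprotection left.

Key step: step 9

Remarks on the chemistry:
- Flavanone numbering is used for the flavonoid core (ring B primed); in it the target is (2R,4R). Compounds 9–11 are named with chromene numbering (chromene C6 becomes C4a, the oxygen on chromene C7 becomes O1).
- Compound 21 is assumed to close spontaneously to 22, since the target is drawn as the bridged hemiketal and one of the two equivalent ring B hydroxyls always lies over C4.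
- The sense of induction of the bisphosphine in step 10 is not predicted here. Both antipodes are commercial, the one that gives 2R is used, and the route is written with the (R) ligand.

**Step 1**
Reactants: 1 5-methoxyresorcinol (5-methoxybenzene-1,3-diol)
Product: 2 1-methoxy-3,5-bis(methoxymethoxy)benzene
Conditions: MOMCl (2.5 equiv), i-Pr2NEt (3 equiv), CH2Cl2, 0 °C → rt
Reagents that add atoms: chloromethyl methyl ether, COCCl
Why: Double O-alkylation of the phenols (Williamson-type acetal formation); the two OCH2OCH3 groups are the directing groups for step 2.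

**Step 2**
Reactants: 2 1-methoxy-3,5-bis(methoxymethoxy)benzene; 3 1-bromo-3-methylbut-2-ene
Product: 5 5-methoxy-1,3-bis(methoxymethoxy)-2-(3-methylbut-2-en-1-yl)benzene, via aryllithium 4 (not isolated)
Conditions: n-BuLi (1.1 equiv), THF, 0 °C, 1 h; CuI (10 mol%), then 3, −78 °C → rt
Reagents that add atoms: none
Why: Directed ortho-metalation: the hydrogen between the two acetal groups is removed selectively because both chelate lithium there, while the other two positions have one acetal and one methoxy neighbour. The aryl–metal then displaces bromide from 3 at its primary carbon (copper-assisted SN2 allylation), giving the linear prenyl group.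

**Step 3**
Reactants: 5 5-methoxy-1,3-bis(methoxymethoxy)-2-(3-methylbut-2-en-1-yl)benzene
Product: 6 5-methoxy-2-(3-methylbut-2-en-1-yl)benzene-1,3-diol
Conditions: HCl (1.25 M in MeOH), rt
Reagents that add atoms: none
Why: Acid-catalysed transacetalisation to the solvent removes both aryl MOM ethers. Dilute acid at room temperature is chosen because the freed phenols flank the prenyl group and could add to it (chroman formation) under harsher acid.

**Step 4**
Reactants: 6 5-methoxy-2-(3-methylbut-2-en-1-yl)benzene-1,3-diol; 7 3-methylbut-2-enal
Product: 9 5-methoxy-2,2-dimethyl-8-(3-methylbut-2-en-1-yl)-2H-chromen-7-ol, via ortho-quinone methide 8 (not isolated)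
Conditions: 7 (1.05 equiv), ethylenediammonium diacetate (10 mol%), toluene, 110 °C
Reagents that add atoms: none
Why: Amine-catalysed Knoevenagel-type condensation of the iminium ion of 7 at a ring carbon ortho to a phenol, then oxa-6π-electrocyclisation of 8 (formal [3+3] chromene annulation). Since 6 is symmetric and its position between the hydroxyls is blocked by the prenyl group, only one regioisomer can form; one equivalent of 7 should hold the reaction at the mono-pyran.

**Step 5**
Reactants: 9 5-methoxy-2,2-dimethyl-8-(3-methylbut-2-en-1-yl)-2H-chromen-7-ol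
Product: 10 6-iodo-5-methoxy-2,2-dimethyl-8-(3-methylbut-2-en-1-yl)-2H-chromen-7-ol
Conditions: I2 (1.0 equiv), morpholine (3 equiv), CH2Cl2, 0 °C, dark
Reagents that add atoms: iodine, II
Why: Electrophilic aromatic iodination at the single remaining ring position, which is ortho to the phenol, ortho to the methoxy group and para to the pyran oxygen. The amine-bound iodine is a weak electrophile that should be consumed by this very electron-rich carbon before it engages the prenyl or chromene double bond.

**Step 6**
Reactants: 10 6-iodo-5-methoxy-2,2-dimethyl-8-(3-methylbut-2-en-1-yl)-2H-chromen-7-ol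
Product: 11 6-iodo-5-methoxy-2,2-dimethyl-8-(3-methylbut-2-en-1-yl)-2H-chromen-7-yl acetate
Conditions: Ac2O, pyridine, DMAP (cat.), CH2Cl2, rt
Reagents that add atoms: acetic anhydride, CC(=O)OC(C)=O
Why: O-acylation of the hindered phenol under nucleophilic catalysis. The acetate keeps the oxygen from acting as a phenoxide during oxidative addition and alkynyl transfer in step 9 and is removed there by the amine, so no separate deprotection is needed.

**Step 7**
Reactants: 12 2,6-dihydroxybenzaldehyde
Product: 13 2,6-bis(methoxymethoxy)benzaldehyde
Conditions: MOMCl (3 equiv), i-Pr2NEt (4 equiv), DMF, 0 °C → rt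
Reagents that add atoms: chloromethyl methyl ether, COCCl
Why: Double O-alkylation; excess reagent and a polar solvent are used because both hydroxyls are hydrogen-bonded to the aldehyde.

**Step 8**
Reactants: 13 2,6-bis(methoxymethoxy)benzaldehyde
Product: 14 2-ethynyl-1,3-bis(methoxymethoxy)benzene
Conditions: dimethyl (1-diazo-2-oxopropyl)phosphonate (1.3 equiv), K2CO3 (2 equiv), MeOH, 0 °C → rt
Reagents that add atoms: dimethyl (1-diazo-2-oxopropyl)phosphonate, COP(=O)(OC)C(=[N+]=[N-])C(C)=O
Why: Seyferth–Gilbert homologation with the Ohira–Bestmann reagent: methoxide deacetylates the reagent, the diazomethylphosphonate anion adds to the aldehyde, and loss of dimethyl phosphate and N2 with a 1,2-hydride shift of the alkylidene carbene gives the terminal alkyne. The aldehyde cannot enolise and MOM ethers are stable to K2CO3 in methanol.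

**Step 9**
Reactants: 11 6-iodo-5-methoxy-2,2-dimethyl-8-(3-methylbut-2-en-1-yl)-2H-chromen-7-yl acetate; 14 2-ethynyl-1,3-bis(methoxymethoxy)benzene; 15 carbon monoxide
Product: 18 2-[2,6-bis(methoxymethoxy)phenyl]-5-methoxy-8,8-dimethyl-10-(3-methylbut-2-en-1-yl)-4H,8H-pyrano[3,2-g]chromen-4-one (the flavone), via ortho-acetoxyaryl ynone 16 (not isolated), via ortho-hydroxyaryl enaminone 17 (not isolated)
Conditions: PdCl2(PPh3)2 (5 mol%), dppp (5 mol%), thiourea (5 mol%), CO (1 atm), Et2NH, DBU (2 equiv), 40 → 50 °C
Reagents that add atoms: none
Why: PdCl2(PPh3)2 is reduced in situ to zerovalent palladium, which inserts into the C–I bond of 11; 15 then inserts to give an aroyl complex of divalent palladium, the amine-deprotonated alkyne 14 is transferred to the metal, and reductive elimination gives ynone 16, creating C4a–C4 and C4–C3. Et2NH cleaves the acetate and adds to the ynone to give enaminone 17, whose freed phenol oxygen attacks C2 and expels the amine, forming O1–C2 and closing ring C. The closest known reaction type is the palladium-catalysed carbonylative annulation of ortho-iodophenols or their acetates with terminal arylacetylenes to flavones (carbonylative Sonogashira coupling followed by oxa-Michael closure). Ring C closes in the 6-endo mode (6-endo-dig with respect to the ynone, in practice an addition–elimination on 17). No stereocentre is formed. Carbonylative coupling must win over direct alkynylation, which would end in a 2-arylbenzofuran; the CO atmosphere, the fast CO insertion of an electron-rich aryl–palladium bond and the acetate, which prevents a palladium phenoxide, should secure this, with thiourea and dppp keeping the catalyst alive under CO at low temperature. 6-Endo closure must win over 5-exo-dig closure to the aurone; the secondary amine secures it, because in 17 only C2 is electrophilic. The prenyl and chromene double bonds are meta to the reacting carbon and cannot reach the acyl–palladium centre, and the MOM ethers are inert to amine base.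

**Step 10**
Reactants: 18 2-[2,6-bis(methoxymethoxy)phenyl]-5-methoxy-8,8-dimethyl-10-(3-methylbut-2-en-1-yl)-4H,8H-pyrano[3,2-g]chromen-4-one
Product: 20 (2R)-2-[2,6-bis(methoxymethoxy)phenyl]-5-methoxy-8,8-dimethyl-10-(3-methylbut-2-en-1-yl)-2,3-dihydro-4H,8H-pyrano[3,2-g]chromen-4-one, via silyl enol ether 19 (not isolated)
Conditions: Cu(OAc)2 (5 mol%), (R)-DTBM-SEGPHOS (5.5 mol%), (EtO)2MeSiH (3 equiv), toluene, 0 °C → rt; then 1 M aq. HCl, THF, 0 °C
Reagents that add atoms: none
Why: Copper hydride conjugate reduction (asymmetric 1,4-hydrosilylation of a chromone): the bisphosphine-bound CuH adds hydride to C2, the β-carbon of the enone, and the copper enolate is silylated by the silane to 19, which regenerates CuH and shields C4 from 1,2-reduction. The R configuration at C2 is set by the chiral ligand, which selects one face of the planar flavone (catalyst control); cold dilute acid then releases the ketone without touching C2.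

**Step 11**
Reactants: 20 (2R)-2-[2,6-bis(methoxymethoxy)phenyl]-5-methoxy-8,8-dimethyl-10-(3-methylbut-2-en-1-yl)-2,3-dihydro-4H,8H-pyrano[3,2-g]chromen-4-one
Product: 22 the (2R,4R) bridged hemiketal target, via free dihydroxyflavanone 21 (not isolated)
Conditions: 3 M aq. HCl, THF, rt → 40 °C
Reagents that add atoms: none
Why: Aqueous acid hydrolyses both aryl MOM acetals to 21; either of the two equivalent ring B hydroxyls then adds to the C4 ketone (6-exo-trig hemiketalisation), which is possible only from the face that carries the C2 aryl group, so C4 forms as R under control of C2. No base is present, so retro-oxa-Michael opening is avoided, and no alcohol is present, so the hemiketal cannot be trapped as a mixed ketal.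

**Compound list**

1 | 5-methoxyresorcinol (5-methoxybenzene-1,3-diol) | COc1cc(O)cc(O)c1 | starting material
2 | 1-methoxy-3,5-bis(methoxymethoxy)benzene | COCOc1cc(OC)cc(OCOC)c1 | intermediate
3 | 1-bromo-3-methylbut-2-ene | CC(C)=CCBr | starting material
4 | [4-methoxy-2,6-bis(methoxymethoxy)phenyl]lithium | [Li]c1c(OCOC)cc(OC)cc1OCOC | intermediate (not isolated)
5 | 5-methoxy-1,3-bis(methoxymethoxy)-2-(3-methylbut-2-en-1-yl)benzene | COCOc1cc(OC)cc(OCOC)c1CC=C(C)C | intermediate
6 | 5-methoxy-2-(3-methylbut-2-en-1-yl)benzene-1,3-diol | COc1cc(O)c(CC=C(C)C)c(O)c1 | intermediate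
7 | 3-methylbut-2-enal | CC(C)=CC=O | starting material
8 | (6Z)-3-hydroxy-5-methoxy-6-(3-methylbut-2-en-1-ylidene)-2-(3-methylbut-2-en-1-yl)cyclohexa-2,4-dien-1-one | O=C1C(CC=C(C)C)=C(O)C=C(OC)/C1=C/C=C(C)C | intermediate (not isolated)
9 | 5-methoxy-2,2-dimethyl-8-(3-methylbut-2-en-1-yl)-2H-chromen-7-ol | COc1cc(O)c(CC=C(C)C)c2OC(C)(C)C=Cc12 | intermediate
10 | 6-iodo-5-methoxy-2,2-dimethyl-8-(3-methylbut-2-en-1-yl)-2H-chromen-7-ol | COc1c(I)c(O)c(CC=C(C)C)c2OC(C)(C)C=Cc12 | intermediate
11 | 6-iodo-5-methoxy-2,2-dimethyl-8-(3-methylbut-2-en-1-yl)-2H-chromen-7-yl acetate | COc1c(I)c(OC(C)=O)c(CC=C(C)C)c2OC(C)(C)C=Cc12 | intermediate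
12 | 2,6-dihydroxybenzaldehyde | O=Cc1c(O)cccc1O | starting material
13 | 2,6-bis(methoxymethoxy)benzaldehyde | O=Cc1c(OCOC)cccc1OCOC | intermediate
14 | 2-ethynyl-1,3-bis(methoxymethoxy)benzene | C#Cc1c(OCOC)cccc1OCOC | intermediate
15 | carbon monoxide | [C-]#[O+] | starting material
16 | 6-{3-[2,6-bis(methoxymethoxy)phenyl]prop-2-ynoyl}-5-methoxy-2,2-dimethyl-8-(3-methylbut-2-en-1-yl)-2H-chromen-7-yl acetate | COc1c(C(=O)C#Cc3c(OCOC)cccc3OCOC)c(OC(C)=O)c(CC=C(C)C)c2OC(C)(C)C=Cc12 | intermediate (not isolated)
17 | (2E)-3-[2,6-bis(methoxymethoxy)phenyl]-3-(diethylamino)-1-[7-hydroxy-5-methoxy-2,2-dimethyl-8-(3-methylbut-2-en-1-yl)-2H-chromen-6-yl]prop-2-en-1-one | COc1c(C(=O)/C=C(\c3c(OCOC)cccc3OCOC)N(CC)CC)c(O)c(CC=C(C)C)c2OC(C)(C)C=Cc12 | intermediate (not isolated)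
18 | 2-[2,6-bis(methoxymethoxy)phenyl]-5-methoxy-8,8-dimethyl-10-(3-methylbut-2-en-1-yl)-4H,8H-pyrano[3,2-g]chromen-4-one | COc1c2c(c(CC=C(C)C)c3c1C(=O)C=C(O3)c1c(OCOC)cccc1OCOC)OC(C)(C)C=C2 | intermediate
19 | {[(2R)-2-[2,6-bis(methoxymethoxy)phenyl]-5-methoxy-8,8-dimethyl-10-(3-methylbut-2-en-1-yl)-2H,8H-pyrano[3,2-g]chromen-4-yl]oxy}(diethoxy)methylsilane | COc1c2c(c(CC=C(C)C)c3c1C(O[Si](C)(OCC)OCC)=C[C@@H](O3)c1c(OCOC)cccc1OCOC)OC(C)(C)C=C2 | intermediate (not isolated)
20 | (2R)-2-[2,6-bis(methoxymethoxy)phenyl]-5-methoxy-8,8-dimethyl-10-(3-methylbut-2-en-1-yl)-2,3-dihydro-4H,8H-pyrano[3,2-g]chromen-4-one | COc1c2c(c(CC=C(C)C)c3c1C(=O)C[C@@H](O3)c1c(OCOC)cccc1OCOC)OC(C)(C)C=C2 | intermediate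
21 | (2R)-2-(2,6-dihydroxyphenyl)-5-methoxy-8,8-dimethyl-10-(3-methylbut-2-en-1-yl)-2,3-dihydro-4H,8H-pyrano[3,2-g]chromen-4-one | COc1c2c(c(CC=C(C)C)c3c1C(=O)C[C@@H](O3)c1c(O)cccc1O)OC(C)(C)C=C2 | intermediate (not isolated)
22 | (2R,4R) bridged hemiketal (flavanone numbering): 4-hydroxy-5-methoxy-8-prenylflavan with a 2,2-dimethylpyran fused at C6–C7 (oxygen on C7), one ring B ortho oxygen bonded to C4, the other ring B ortho hydroxyl free | COc1c2c(c(CC=C(C)C)c3c1[C@@]1(O)C[C@@H](O3)c3c(O)cccc3O1)OC(C)(C)C=C2 | target

**Step count and uncertain steps**

Total step count: 11. Longest linear sequence: 9 steps (steps 1–6 and 9–11, from 1); steps 7 and 8 are a two-step branch that joins at step 9.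

Step 9 (key step). Oxidative addition at a C–I bond flanked by methoxy and acetoxy groups may be slow. The alkyne may then be transferred before CO inserts, and closure of that product would give a 2-arylbenzofuran; premature loss of the acetate would favour the same path. Fallback, from 9 back to 18 without palladium: magnesium-mediated ortho-formylation of 9 (MgCl2, Et3N, paraformaldehyde, MeCN, reflux) should give 7-hydroxy-5-methoxy-2,2-dimethyl-8-(3-methylbut-2-en-1-yl)-2H-chromene-6-carbaldehyde F1. Addition of excess lithium acetylide F2 (from 14 and n-BuLi, THF, −78 → 0 °C) should give the racemic propargylic alcohol F3. MnO2 in CH2Cl2 should oxidise F3 to the ortho-hydroxyaryl ynone F4. Et2NH in ethanol at room temperature should then close F4 through 17 to 18.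

Step 10. Hydride delivery to C2 may be slow or poorly face-selective, because the aryl group on C2 is twisted and di-ortho-substituted. Competing 1,2-reduction at C4 or hydrocupration of the styrene-type chromene double bond would also lower the outcome. Fallback, from 18 back to 20: conjugate reduction with LiBH(s-Bu)3 (THF, −78 °C) should give the racemic flavanone F5. Kinetic resolution by asymmetric transfer hydrogenation with RuCl[(S,S)-TsDPEN](p-cymene) or its antipode (HCO2H/Et3N), stopped near half conversion, should reduce the 2S enantiomer to the cis-flavan-4-ol F6 and leave 20. At most half of the material is retained in this way.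

Step 11. Before the hemiketal locks the bicycle, acid may ionise the C2–O1 bond and erode the configuration. Slow hydration of the prenyl group, capture of formaldehyde-derived cations by the resorcinol ring B, or incomplete removal of the second acetal may also occur. Fallback, from 18 back to 21 and so to 22, with the acid step moved to a stage that has no stereocentre: HCl in methanol at 50 °C should convert 18 into the 2',6'-dihydroxyflavone F7. TBSCl and imidazole in DMF should give the bis(tert-butyldimethylsilyl) ether F8. Reduction as in step 10 should give, through the silyl enol ether F9, the (2R)-bis-silyl flavanone F10. Bu4NF buffered with acetic acid (THF, 0 °C) should then release 21, which closes to 22.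

Step 5. Iodine may be captured by the prenyl double bond with ring closure by the neighbouring hydroxyl (iodoetherification), or may add across the chromene double bond, in competition with ring iodination. Fallback, from 5 back to 10, with the iodine introduced as an electrophilic quench of an aryl anion before any free phenol or pyran exists: a second directed metalation of 5 (n-BuLi, THF, 0 °C) should give the aryllithium F11, and iodine at −78 °C should give 2-iodo-1-methoxy-3,5-bis(methoxymethoxy)-4-(3-methylbut-2-en-1-yl)benzene F12. Acetal removal as in step 3 should give 4-iodo-5-methoxy-2-(3-methylbut-2-en-1-yl)benzene-1,3-diol F13. Annulation with 7 as in step 4 can then occur at only one position and should pass through the ortho-quinone methide F14 to 10. This detour also removes the over-annulation problem of step 4.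

Step 4. The product still has a phenol with a free ortho position, so a second annulation to a bis-pyran may compete, and the aldehyde may self-condense. Fallback, from 6 back to 9 by a sigmatropic route: mono-O-alkylation of 6 with 3-chloro-3-methylbut-1-yne (K2CO3, KI, CuI cat., acetone, reflux) should give the aryl propargyl ether 5-methoxy-2-(3-methylbut-2-en-1-yl)-3-[(2-methylbut-3-yn-2-yl)oxy]phenol F15, which is purified from diether. Heating in xylene at 140 °C should bring about Claisen rearrangement to the allenylphenol F16, a 1,5-hydrogen shift to 8 and electrocyclisation to 9.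

**Further compounds**

F1 | step 9 | 7-hydroxy-5-methoxy-2,2-dimethyl-8-(3-methylbut-2-en-1-yl)-2H-chromene-6-carbaldehyde | COc1c(C=O)c(O)c(CC=C(C)C)c2OC(C)(C)C=Cc12
F2 | step 9 | {[2,6-bis(methoxymethoxy)phenyl]ethynyl}lithium | [Li]C#Cc1c(OCOC)cccc1OCOC
F3 | step 9 | 6-{3-[2,6-bis(methoxymethoxy)phenyl]-1-hydroxyprop-2-yn-1-yl}-5-methoxy-2,2-dimethyl-8-(3-methylbut-2-en-1-yl)-2H-chromen-7-ol (racemic) | COc1c(C(O)C#Cc3c(OCOC)cccc3OCOC)c(O)c(CC=C(C)C)c2OC(C)(C)C=Cc12
F4 | step 9 | 3-[2,6-bis(methoxymethoxy)phenyl]-1-[7-hydroxy-5-methoxy-2,2-dimethyl-8-(3-methylbut-2-en-1-yl)-2H-chromen-6-yl]prop-2-yn-1-one | COc1c(C(=O)C#Cc3c(OCOC)cccc3OCOC)c(O)c(CC=C(C)C)c2OC(C)(C)C=Cc12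
F5 | step 10 | racemic 2-[2,6-bis(methoxymethoxy)phenyl]-5-methoxy-8,8-dimethyl-10-(3-methylbut-2-en-1-yl)-2,3-dihydro-4H,8H-pyrano[3,2-g]chromen-4-one | COc1c2c(c(CC=C(C)C)c3c1C(=O)CC(O3)c1c(OCOC)cccc1OCOC)OC(C)(C)C=C2
F6 | step 10 | (2S,4S)-2-[2,6-bis(methoxymethoxy)phenyl]-5-methoxy-8,8-dimethyl-10-(3-methylbut-2-en-1-yl)-3,4-dihydro-2H,8H-pyrano[3,2-g]chromen-4-ol (cis) | COc1c2c(c(CC=C(C)C)c3c1[C@@H](O)C[C@H](O3)c1c(OCOC)cccc1OCOC)OC(C)(C)C=C2
F7 | step 11 | 2-(2,6-dihydroxyphenyl)-5-methoxy-8,8-dimethyl-10-(3-methylbut-2-en-1-yl)-4H,8H-pyrano[3,2-g]chromen-4-one | COc1c2c(c(CC=C(C)C)c3c1C(=O)C=C(O3)c1c(O)cccc1O)OC(C)(C)C=C2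
F8 | step 11 | 2-{2,6-bis[(tert-butyldimethylsilyl)oxy]phenyl}-5-methoxy-8,8-dimethyl-10-(3-methylbut-2-en-1-yl)-4H,8H-pyrano[3,2-g]chromen-4-one | COc1c2c(c(CC=C(C)C)c3c1C(=O)C=C(O3)c1c(O[Si](C)(C)C(C)(C)C)cccc1O[Si](C)(C)C(C)(C)C)OC(C)(C)C=C2
F9 | step 11 | (2R)-2-{2,6-bis[(tert-butyldimethylsilyl)oxy]phenyl}-4-{[diethoxy(methyl)silyl]oxy}-5-methoxy-8,8-dimethyl-10-(3-methylbut-2-en-1-yl)-2H,8H-pyrano[3,2-g]chromene | COc1c2c(c(CC=C(C)C)c3c1C(O[Si](C)(OCC)OCC)=C[C@@H](O3)c1c(O[Si](C)(C)C(C)(C)C)cccc1O[Si](C)(C)C(C)(C)C)OC(C)(C)C=C2
F10 | step 11 | (2R)-2-{2,6-bis[(tert-butyldimethylsilyl)oxy]phenyl}-5-methoxy-8,8-dimethyl-10-(3-methylbut-2-en-1-yl)-2,3-dihydro-4H,8H-pyrano[3,2-g]chromen-4-one | COc1c2c(c(CC=C(C)C)c3c1C(=O)C[C@@H](O3)c1c(O[Si](C)(C)C(C)(C)C)cccc1O[Si](C)(C)C(C)(C)C)OC(C)(C)C=C2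
F11 | step 5 | [6-methoxy-2,4-bis(methoxymethoxy)-3-(3-methylbut-2-en-1-yl)phenyl]lithium | COCOc1cc(OC)c([Li])c(OCOC)c1CC=C(C)C
F12 | step 5 | 2-iodo-1-methoxy-3,5-bis(methoxymethoxy)-4-(3-methylbut-2-en-1-yl)benzene | COCOc1cc(OC)c(I)c(OCOC)c1CC=C(C)C
F13 | step 5 | 4-iodo-5-methoxy-2-(3-methylbut-2-en-1-yl)benzene-1,3-diol | COc1cc(O)c(CC=C(C)C)c(O)c1I
F14 | step 5 | (6Z)-3-hydroxy-4-iodo-5-methoxy-6-(3-methylbut-2-en-1-ylidene)-2-(3-methylbut-2-en-1-yl)cyclohexa-2,4-dien-1-one | O=C1C(CC=C(C)C)=C(O)C(I)=C(OC)/C1=C/C=C(C)C
F15 | step 4 | 5-methoxy-2-(3-methylbut-2-en-1-yl)-3-[(2-methylbut-3-yn-2-yl)oxy]phenol | COc1cc(O)c(CC=C(C)C)c(OC(C)(C)C#C)c1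
F16 | step 4 | 5-methoxy-4-(3-methylbuta-1,2-dien-1-yl)-2-(3-methylbut-2-en-1-yl)benzene-1,3-diol | COc1cc(O)c(CC=C(C)C)c(O)c1C=C=C(C)C
A1 | alternative 1 | (2R)-2-[2,6-bis(methoxymethoxy)phenyl]-7-hydroxy-5-methoxy-8-(3-methylbut-2-en-1-yl)-2,3-dihydro-4H-chromen-4-one | COc1cc(O)c(CC=C(C)C)c2c1C(=O)C[C@@H](O2)c1c(OCOC)cccc1OCOC
A2 | alternative 1 | (2R)-2-[2,6-bis(methoxymethoxy)phenyl]-5-bromo-2,3-dihydro-4H-pyran-4-one | O=C1C[C@@H](OC=C1Br)c1c(OCOC)cccc1OCOC
A3 | alternative 1 | (3Z)-1,1-dimethoxy-7-methyl-3-(trimethylsilyloxy)octa-1,3,6-triene | COC(OC)=C/C(O[Si](C)(C)C)=C/CC=C(C)C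
A4 | alternative 2 | (2R)-flavanone ethylene ketal with complete ring A and ring B as 2-hydroxy-6-(triisopropylsilyloxy)phenyl | COc1c2c(c(CC=C(C)C)c3c1C1(OCCO1)C[C@@H](O3)c1c(O)cccc1O[Si](C(C)C)(C(C)C)C(C)C)OC(C)(C)C=C2
A5 | alternative 2 | (2R)-5-methoxy-8,8-dimethyl-10-(3-methylbut-2-en-1-yl)-2-[(triisopropylsilyloxy)ethynyl]-2,3-dihydro-4H,8H-pyrano[3,2-g]chromen-4-one ethylene ketal | COc1c2c(c(CC=C(C)C)c3c1C1(OCCO1)C[C@@H](O3)C#CO[Si](C(C)C)(C(C)C)C(C)C)OC(C)(C)C=C2
A6 | alternative 2 | 1-diazobut-3-en-2-one | C=CC(=O)C=[N+]=[N-]
A7 | alternative 2 | buta-1,3-dien-1-one (vinylketene) | C=CC=C=O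
A8 | alternative 3 | (2R,4R) bridged hemiketal with a cyclohexenone in place of ring B | COc1c2c(c(CC=C(C)C)c3c1[C@@]1(O)C[C@@H](O3)C3=C(O1)CCCC3=O)OC(C)(C)C=C2
A9 | alternative 3 | 5-methoxy-8,8-dimethyl-10-(3-methylbut-2-en-1-yl)-4H,8H-pyrano[3,2-g]chromen-4-one | COc1c2c(c(CC=C(C)C)c3c1C(=O)C=CO3)OC(C)(C)C=C2
A10 | alternative 3 | cyclohexane-1,3-dione | O=C1CCCC(=O)C1
A11 | alternative 3 | 4-[(tert-butyldimethylsilyl)oxy]-5-methoxy-8,8-dimethyl-10-(3-methylbut-2-en-1-yl)-8H-pyrano[3,2-g]chromen-1-ium trifluoromethanesulfonate | COc1c2c(c(CC=C(C)C)c3c1c(O[Si](C)(C)C(C)(C)C)cc[o+]3)OC(C)(C)C=C2.[O-]S(=O)(=O)C(F)(F)F
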